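We start from a one-step world, in which starting material turns into target at one constant per minute. What permits this picture here is that c(dissolved gas) may be nearly constant: the beta target rises from its first readings with no visible lag, so we freeze c(dissolved gas) at one level and assume that level is the same at either charge.

the same everywhere: gas phase 20 mM (held)

|  | starting material | protic impurity | remark | time |
|---|---|---|---|---|
| beta | 0.75 M | 0.050 M | run made earlier |  |
| flask | 0.50 M | 0.0500 M |  | 30 min |

beta run (percent of the starting material charged)

| time / min | target / % |
|---|---|
| 0.500 | 0.5 |
| 1.33 | 2.1 |
| 2.50 | 3.3 |
| 4.00 | 5.7 |
| 5.00 | 6.8 |
| 8.00 | 10.3 |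
| 10.0 | 12.4 |

(each reading ± 0.3 percentage points)

- at the start none of the gas is dissolved
- steps thought possible: gas phase <-> dissolved gas; starting material + dissolved gas -> target; dissolved gas + target -> over-reacted product; dissolved gas <-> dormant form; starting material + protic impurity -> quenched substrate

- amount of target at 30 min, in percent of the starting material charged
- the change that raises the amount of target at 30 min, in percent of the starting material charged most ("none" if none brings more than 2 percentage points) (grey / teal / none)
- amount of target at 30 min, in percent of the starting material charged, after grey

- grey: doubling the transfer coefficient of the gas phase, all else as stated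
- teal: doubling the saturation concentration of gas phase, all else as stated

Taken at face value, the last beta reading, 12.4% at 10.0 min, gives 0.0132 min⁻¹. If we credit the 6.67% of that charge taken by protic impurity, one for one, it gives 0.0143 min⁻¹, and this is our frozen-gas constant, the pseudo-first-order fraction of remaining starting material that becomes target per minute.

From above, with the whole flask charge on that constant, we reckon 34.8%; taking the flask's quench of 10.0% off the charge tightens this to 31.3%. From below, the same quench with the face-value constant, which books every beta shortfall as slowness, gives 29.5%. Teal doubles the frozen level in this picture, whereas grey leaves saturation where it is and can raise c(dissolved gas) just by what that level lacks of saturation, so we commit to teal.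

The forecast gives 30%, 33% after grey, and teal, holding that “the curvature favours mostly kinetic control”, and its 30% lies inside our bracket.

The flask gives 30.5%, inside the bracket, and 30.8% after grey, while teal gains 14 percentage points against 0.28 points for grey.

    gas phase ⇌ dissolved gas, rate k1*(csat - [dissolved gas]) (kL = 0.218 s⁻¹)
    starting material + dissolved gas → target (k = 0.0133 M⁻¹ s⁻¹)
    dissolved gas + target → over-reacted product (k = 0.00519 M⁻¹ s⁻¹)
    dissolved gas ⇌ dormant form (K = 560, k = 1.61 × 10⁻⁴ s⁻¹)
    starting material + protic impurity → quenched substrate (k = 0.0579 M⁻¹ s⁻¹)

In the flask, dissolved gas stood at 97.3% of saturation at 3.00 min and 97.6% at 15.0 min. A neighbour flask with 0.12 M of starting material, all else as here, loses 41.7% to quench by our reckoning, and 0.0143 min⁻¹ then gives 20.3% target; that neighbour flask holds 41.6% quenched substrate and 21.2% target.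

All runs stem from a simulated flask for substances that don't exist.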